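Keep the books on one invariant: I take every mole of solid reagent charged to end, mole for mole, in a product, on the protic impurity, or still in the flask.

| flask | left-handed substrate | right-handed substrate | solid reagent | protic impurity | catalyst | remark | time |
|---|---|---|---|---|---|---|---|
| zeta | 0.40 M | 0.40 M | 1.2 M | 0.40 M | 8 mM | run made earlier |  |
| gamma | 0.60 M | 0.60 M | 1.2 M | 0.40 M | 8 mM | run made earlier |  |
| ochre | 0.80 M | 0.80 M | 1.20 M | 0.400 M | 8.0 mM |  | 5.0 h |
| amber | 0.80 M | 0.80 M | 1.20 M | 0.400 M | 8.0 mM |  | 10 h |

| run | time / h | left-handed product / % | right-handed product / % |
|---|---|---|---|
| zeta | 0.500 | 0.8 | 0 |
| zeta | 1.00 | 1.1 | 0 |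
| zeta | 2.50 | 4.5 | 2.5 |
| zeta | 6.00 | 11.1 | 8.4 |
| gamma | 0.500 | 0.2 | 0 |
| gamma | 1.00 | 1.0 | 0 |
| gamma | 2.50 | 4.1 | 1.5 |
| gamma | 6.00 | 10.8 | 8.1 |

(each reading ± 0.5 percentage points)

- which of the two ends with the higher excess of left-handed product over right-handed product in the product ("neither" if they lie within 2 percentage points) (ochre / amber / neither)
- excess of left-handed product over right-handed product in the product at the end, ochre
- excess of left-handed product over right-handed product in the product at the end, amber

- catalyst is single-handed; left-handed substrate and right-handed substrate are mirror images of each other, charged as a racemate, each of them at the stated concentration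
- solid reagent is a solid; its amount is given per volume of the solution
- at the start none of the solid reagent is in solution
- an excess is the difference of the two amounts in percent of their sum
- an excess is below zero if the other one leads

Read the runs zeta and gamma first. Their percent curves agree within the scatter of 0.5 percentage points although their substrate charges differ, so treat the rate as first order in substrate (pseudo-first-order): substrate concentration sets the order, and percents carry over to ochre and amber. Late total product grows at a feed F of 0.0369 /h of the charge, and it extrapolates back to a lag t0 of 0.791 h. The gap D, left-handed minus right-handed product, reads 2.7 points at the last readings. Take D as steady and define the memory time τ = D/F, the hours of feed that the gap is worth, 0.733 h. The excess at time t is then τ/(t − t0).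

Now write the ledger for ochre and amber, which share one charge. Credit 1.20 M of solid reagent. Debit up to 0.400 M to the protic impurity, which leaves room for 0.800 M of product. That is less than the 1.60 M of substrate, so solid reagent is the limiting reagent and total product stops at 50.0% of the charge. Debit product at F: 0.248 M in ochre and 0.543 M in amber, less than the room. Staying below the room does not guarantee a steady feed, so holding F in both flasks is my assumption, and on that assumption the line meets the room at 14.4 h. My reckoning gives ochre 17.4% and amber 7.95%.

The forecast chose ochre, with 16% (11% to 22%) for ochre, below mine, and 8% (5% to 12%) for amber, on the ground that “The excess dilutes with time”. The flask gives 18.9% for ochre and 7.64% for amber, so ochre ends higher.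

    partner + protic impurity → quenched reagent (k = 0.907 /M/h)
    left-handed product ⇌ right-handed product (k = 0.532 /h)
    solid reagent ⇌ partner, rate k3*(cs3 - [partner]) while solid is left; crystals form when [partner] > cs3 (solubility = 0.490 M, k = 0.259 /h)
    partner + catalyst + right-handed substrate → catalyst + right-handed product (k = 4.18 /M²/h)
    partner + catalyst + left-handed substrate → catalyst + left-handed product (k = 77.8 /M²/h)

Left-handed product passes to right-handed product with a forward half-life of 1.3 h, shorter than the 5.0 h of ochre. In ochre, 14.1% reacted at that excess makes a gap of 2.7 points, beside the D of 2.7 points read from the runs. The neighbour flask, ochre left until 20 h, is read later than the 14.4 h at which the reckoned line meets the room. There τ/(t − t0) gives 3.82%, and the flask gives 0.740%.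

The numbers in the tables are calculated on assumed constants; noise was put on by code.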